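**Retrosynthetic overview**

1. Target 18 (all-cis) ⇒ syn-hydrogenation of the C1=C2 bond of a 1-aryl-3,4-dihydronaphthalene-2-carboxylate, which sets C1 and C2 together, anti to the C3 side chain; ring C is attached just before by Suzuki coupling at a C1 enol triflate.
2. The triflate comes from a tetralone β-keto ester whose ring B is closed at C3–C4 by photoenolization/6π-electrocyclization of an acyclic 2-aroyl alkylidene ester; this creates C3, the only stereocenter that needs reagent control.
3. Enabling feature: C4 is a benzylic carbon on C4a, ortho to C8a, which carries C1. With C1 as a ketone, the C4–H bonds lie 1,5 to the carbonyl oxygen, so ring A, C1 and C4 become a hydroxy-o-quinodimethane, and the C1 substituent C2=C3 completes the hexatriene C4=C4a–C8a=C1–C2=C3.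
4. The acyclic precursor comes from creosol (ring A with C4 as its methyl group): O-benzylation, acylation para to OMe (C1), Claisen condensation (C2 and its ester carbon), Knoevenagel condensation (C3 and its CH2O carbon).
5. Ring order: ring A is bought, ring B is closed in step 5, ring C is joined in step 7.

Key step: step 5

Remark: the SMILES is read as the (1S,2S,3R) isomer, in which the C1 aryl group and the C2 and C3 hydroxymethyl groups are mutually cis. Tetralin locants are used throughout (C1 carries the aryl group, C4 is the benzylic CH2; ring A = benzo ring, ring B = saturated ring, ring C = pendant aryl ring).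

**Route**

Step 1
Reactants: 1 2-methoxy-4-methylphenol (creosol); 2 benzyl bromide
Product: 3 1-(benzyloxy)-2-methoxy-4-methylbenzene
Conditions: K2CO3, acetone, reflux
Reagents that add atoms: benzyl bromide, BrCc1ccccc1
Why: Williamson ether synthesis (phenoxide SN2 on the benzylic bromide); the benzyl group is chosen because it is removed later in the hydrogenation step.

Step 2
Reactants: 3 1-(benzyloxy)-2-methoxy-4-methylbenzene; 4 acetic anhydride
Product: 5 1-[5-(benzyloxy)-4-methoxy-2-methylphenyl]ethan-1-one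
Conditions: Ac2O, Bi(OTf)3 (5 mol%), MeNO2, 50 °C
Reagents that add atoms: acetic anhydride, CC(=O)OC(C)=O
Why: Friedel–Crafts acylation at the position para to OMe and ortho to the methyl group, the most activated and least hindered site of a 3,4-dialkoxytoluene, under a mild triflate catalyst that should spare the benzyl ether.

Step 3
Reactants: 5 1-[5-(benzyloxy)-4-methoxy-2-methylphenyl]ethan-1-one; 6 dimethyl carbonate
Product: 7 methyl 3-[5-(benzyloxy)-4-methoxy-2-methylphenyl]-3-oxopropanoate
Conditions: NaH, (MeO)2CO, toluene, reflux; then aq. HCl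
Reagents that add atoms: dimethyl carbonate, COC(=O)OC
Why: crossed Claisen condensation of the methyl ketone enolate with dimethyl carbonate, driven by formation of the β-keto ester enolate.

Step 4
Reactants: 7 methyl 3-[5-(benzyloxy)-4-methoxy-2-methylphenyl]-3-oxopropanoate; 8 2-[(tert-butyldimethylsilyl)oxy]acetaldehyde
Product: 9 methyl 2-[5-(benzyloxy)-4-methoxy-2-methylbenzoyl]-4-[(tert-butyldimethylsilyl)oxy]but-2-enoate (E/Z mixture)
Conditions: piperidine (10 mol%), AcOH (10 mol%), 4 Å MS, CH2Cl2, 0 °C to rt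
Reagents that add atoms: 2-[(tert-butyldimethylsilyl)oxy]acetaldehyde, O=CCO[Si](C)(C)C(C)(C)C
Why: Knoevenagel condensation of the active methylene with the aldehyde; the double-bond geometry need not be controlled because both isomers interconvert under the irradiation of step 5.

Step 5
Reactants: 9 methyl 2-[5-(benzyloxy)-4-methoxy-2-methylbenzoyl]-4-[(tert-butyldimethylsilyl)oxy]but-2-enoate
Product: 11 methyl (3R)-7-(benzyloxy)-3-{[(tert-butyldimethylsilyl)oxy]methyl}-1-hydroxy-6-methoxy-3,4-dihydronaphthalene-2-carboxylate, via photoenol 10 (not isolated)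
Conditions: Ti(OiPr)4 (1.1 equiv), TADDOL (1.2 equiv, enantiomer chosen for the required face of C3), 4 Å MS, toluene, rt; then hν (365 nm), −40 °C
Reagents that add atoms: none
Why: Proposed new method: excitation of the aryl ketone (n,π*) is followed by 1,5-hydrogen transfer from the C4 methyl group to the carbonyl oxygen, giving the (E)-hydroxy-o-quinodimethane 10 (the Z isomer reverts to 9 by 1,5-hydrogen shift), and 10 is a hexatriene C4=C4a–C8a=C1–C2=C3 that closes thermally by disrotatory 6π-electrocyclization, forming C3–C4, restoring ring A and leaving the enol of the β-keto ester. The closest known reactions are the photoenolization/Diels–Alder reaction of o-methylaryl carbonyl compounds, including its enantioselective version with Ti(OiPr)4 and TADDOL ligands, and the 6π-closure of 2-methylbenzophenone photoenols onto their inside aryl group; an alkylidene ester as the inside 2π-partner has not been shown. Ring B is closed in the electrocyclic mode, and both double-bond isomers of 9 funnel into it because they interconvert under the irradiation. The new stereocenter C3 is set when C4 bonds to one face of C3: the Ti(OiPr)2(TADDOLate) unit, bound to the dienol oxygen at C1 and chelated by the C2 ester carbonyl, fixes the helical twist about C1–C2 and, with a ligand of the appropriate handedness, is expected to admit only the sense that gives (3R). The step needs closure at C4 and nowhere else, which the substrate secures because only this closure re-forms the benzene ring and no other π-bond is attached to C1.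

Step 6
Reactants: 11 methyl (3R)-7-(benzyloxy)-3-{[(tert-butyldimethylsilyl)oxy]methyl}-1-hydroxy-6-methoxy-3,4-dihydronaphthalene-2-carboxylate; 12 trifluoromethanesulfonic anhydride
Product: 13 methyl (3R)-7-(benzyloxy)-3-{[(tert-butyldimethylsilyl)oxy]methyl}-6-methoxy-1-{[(trifluoromethyl)sulfonyl]oxy}-3,4-dihydronaphthalene-2-carboxylate
Conditions: Tf2O, iPr2NEt, CH2Cl2, −78 °C
Reagents that add atoms: trifluoromethanesulfonic anhydride, O=S(=O)(OS(=O)(=O)C(F)(F)F)C(F)(F)F
Why: O-sulfonylation of the β-keto ester enol gives the vinyl triflate; the hindered amine and low temperature should leave C3 and the silyl ether untouched.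

Step 7
Reactants: 13 methyl (3R)-7-(benzyloxy)-3-{[(tert-butyldimethylsilyl)oxy]methyl}-6-methoxy-1-{[(trifluoromethyl)sulfonyl]oxy}-3,4-dihydronaphthalene-2-carboxylate; 14 [4-(benzyloxy)-3-methoxyphenyl]boronic acid
Product: 15 methyl (3R)-7-(benzyloxy)-1-[4-(benzyloxy)-3-methoxyphenyl]-3-{[(tert-butyldimethylsilyl)oxy]methyl}-6-methoxy-3,4-dihydronaphthalene-2-carboxylate
Conditions: Pd(PPh3)4 (5 mol%), K3PO4, 1,4-dioxane/H2O, 80 °C
Reagents that add atoms: [4-(benzyloxy)-3-methoxyphenyl]boronic acid, COc1cc(B(O)O)ccc1OCc1ccccc1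
Why: Suzuki–Miyaura coupling of an ester-activated vinyl triflate attaches ring C at C1 and places the C1=C2 double bond for the next step; C3 carries no carbonyl group and should not epimerize under the mild base.

Step 8
Reactants: 15 methyl (3R)-7-(benzyloxy)-1-[4-(benzyloxy)-3-methoxyphenyl]-3-{[(tert-butyldimethylsilyl)oxy]methyl}-6-methoxy-3,4-dihydronaphthalene-2-carboxylate
Product: 16 methyl (1S,2S,3R)-3-{[(tert-butyldimethylsilyl)oxy]methyl}-7-hydroxy-1-(4-hydroxy-3-methoxyphenyl)-6-methoxy-1,2,3,4-tetrahydronaphthalene-2-carboxylate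
Conditions: H2 (50 bar), Pd(OH)2/C, EtOAc/THF, 40 °C
Reagents that add atoms: none
Why: heterogeneous hydrogenation adds both hydrogens syn to the face of C1=C2 opposite the C3 CH2OTBS group, which is pseudoaxial through A(1,2) strain with the C2 ester, so the aryl, ester and CH2OTBS groups should end all-cis (1S,2S), while both benzyl ethers are hydrogenolysed in the same operation.

Step 9
Reactants: 16 methyl (1S,2S,3R)-3-{[(tert-butyldimethylsilyl)oxy]methyl}-7-hydroxy-1-(4-hydroxy-3-methoxyphenyl)-6-methoxy-1,2,3,4-tetrahydronaphthalene-2-carboxylate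
Product: 17 [(1S,2S,3R)-3-{[(tert-butyldimethylsilyl)oxy]methyl}-7-hydroxy-1-(4-hydroxy-3-methoxyphenyl)-6-methoxy-1,2,3,4-tetrahydronaphthalen-2-yl]methanol
Conditions: LiAlH4, THF, 0 °C
Reagents that add atoms: none
Why: hydride reduction of the ester to the primary alcohol is fast at low temperature and should outrun epimerization of the all-cis C2 center.

Step 10
Reactants: 17 [(1S,2S,3R)-3-{[(tert-butyldimethylsilyl)oxy]methyl}-7-hydroxy-1-(4-hydroxy-3-methoxyphenyl)-6-methoxy-1,2,3,4-tetrahydronaphthalen-2-yl]methanol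
Product: 18 [(1S,2S,3R)-7-hydroxy-1-(4-hydroxy-3-methoxyphenyl)-3-(hydroxymethyl)-6-methoxy-1,2,3,4-tetrahydronaphthalen-2-yl]methanol
Conditions: HCl (cat.), MeOH, 0 °C to rt
Reagents that add atoms: none
Why: acid-catalysed methanolysis of the primary silyl ether releases the second hydroxymethyl group without touching any stereocenter.

**Compound list**

1 | 2-methoxy-4-methylphenol (creosol) | Cc1ccc(O)c(OC)c1 | starting material
2 | benzyl bromide | BrCc1ccccc1 | starting material
3 | 1-(benzyloxy)-2-methoxy-4-methylbenzene | Cc1ccc(OCc2ccccc2)c(OC)c1 | intermediate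
4 | acetic anhydride | CC(=O)OC(C)=O | starting material
5 | 1-[5-(benzyloxy)-4-methoxy-2-methylphenyl]ethan-1-one | CC(=O)c1cc(OCc2ccccc2)c(OC)cc1C | intermediate
6 | dimethyl carbonate | COC(=O)OC | starting material
7 | methyl 3-[5-(benzyloxy)-4-methoxy-2-methylphenyl]-3-oxopropanoate | COC(=O)CC(=O)c1cc(OCc2ccccc2)c(OC)cc1C | intermediate
8 | 2-[(tert-butyldimethylsilyl)oxy]acetaldehyde | O=CCO[Si](C)(C)C(C)(C)C | starting material
9 | methyl 2-[5-(benzyloxy)-4-methoxy-2-methylbenzoyl]-4-[(tert-butyldimethylsilyl)oxy]but-2-enoate (E/Z mixture, geometry left open on purpose) | COC(=O)C(=CCO[Si](C)(C)C(C)(C)C)C(=O)c1cc(OCc2ccccc2)c(OC)cc1C | intermediate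
10 | (E)-photoenol of 9: methyl 2-{(E)-[3-(benzyloxy)-4-methoxy-6-methylidenecyclohexa-2,4-dien-1-ylidene](hydroxy)methyl}-4-[(tert-butyldimethylsilyl)oxy]but-2-enoate (held on titanium in the flask) | C=C1C=C(OC)C(OCc2ccccc2)=C/C1=C(\O)C(C(=O)OC)=CCO[Si](C)(C)C(C)(C)C | intermediate
11 | methyl (3R)-7-(benzyloxy)-3-{[(tert-butyldimethylsilyl)oxy]methyl}-1-hydroxy-6-methoxy-3,4-dihydronaphthalene-2-carboxylate (enol form of the tetralone β-keto ester) | COC(=O)C1=C(O)c2cc(OCc3ccccc3)c(OC)cc2C[C@H]1CO[Si](C)(C)C(C)(C)C | intermediate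
12 | trifluoromethanesulfonic anhydride | O=S(=O)(OS(=O)(=O)C(F)(F)F)C(F)(F)F | starting material
13 | methyl (3R)-7-(benzyloxy)-3-{[(tert-butyldimethylsilyl)oxy]methyl}-6-methoxy-1-{[(trifluoromethyl)sulfonyl]oxy}-3,4-dihydronaphthalene-2-carboxylate | COC(=O)C1=C(OS(=O)(=O)C(F)(F)F)c2cc(OCc3ccccc3)c(OC)cc2C[C@H]1CO[Si](C)(C)C(C)(C)C | intermediate
14 | [4-(benzyloxy)-3-methoxyphenyl]boronic acid | COc1cc(B(O)O)ccc1OCc1ccccc1 | starting material
15 | methyl (3R)-7-(benzyloxy)-1-[4-(benzyloxy)-3-methoxyphenyl]-3-{[(tert-butyldimethylsilyl)oxy]methyl}-6-methoxy-3,4-dihydronaphthalene-2-carboxylate | COC(=O)C1=C(c2ccc(OCc3ccccc3)c(OC)c2)c2cc(OCc3ccccc3)c(OC)cc2C[C@H]1CO[Si](C)(C)C(C)(C)C | intermediate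
16 | methyl (1S,2S,3R)-3-{[(tert-butyldimethylsilyl)oxy]methyl}-7-hydroxy-1-(4-hydroxy-3-methoxyphenyl)-6-methoxy-1,2,3,4-tetrahydronaphthalene-2-carboxylate | COc1cc([C@H]2c3cc(O)c(OC)cc3C[C@@H](CO[Si](C)(C)C(C)(C)C)[C@H]2C(=O)OC)ccc1O | intermediate
17 | [(1S,2S,3R)-3-{[(tert-butyldimethylsilyl)oxy]methyl}-7-hydroxy-1-(4-hydroxy-3-methoxyphenyl)-6-methoxy-1,2,3,4-tetrahydronaphthalen-2-yl]methanol | COc1cc([C@H]2c3cc(O)c(OC)cc3C[C@@H](CO[Si](C)(C)C(C)(C)C)[C@H]2CO)ccc1O | intermediate
18 | [(1S,2S,3R)-7-hydroxy-1-(4-hydroxy-3-methoxyphenyl)-3-(hydroxymethyl)-6-methoxy-1,2,3,4-tetrahydronaphthalen-2-yl]methanol | COc1cc([C@H]2c3cc(O)c(OC)cc3C[C@@H](CO)[C@H]2CO)ccc1O | target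

**Step count**

Total steps: 10. Longest linear sequence: 10 (from 1 to 18).

**Steps most likely to fail**

Step 5 (Proposed new method). Two processes may go wrong. The excited aroyl-enoate may relax by twisting about C2=C3 faster than it abstracts the C4 hydrogen, which would starve the photoenol channel. Photoenol that cyclizes before titanium binds it would close without facial bias and erode the enantiomeric purity at C3. The sense of induction of the ligand has to be found by trial; the enantiomer that proves to deliver (3R)-11 would be used. The fallback uses known anionic chemistry (a Michael–Dieckmann annulation, in which ring B closes at C1–C2 rather than C3–C4); it sets out from 5 and comes back at 11. Haloform oxidation of 5 (NaOCl, dioxane/H2O) should give 5-(benzyloxy)-4-methoxy-2-methylbenzoic acid F1, and MeI/K2CO3 in DMF the ester methyl 5-(benzyloxy)-4-methoxy-2-methylbenzoate F2. Lateral lithiation of F2 (LiN(iPr)2, THF, −78 °C) and conjugate addition to methyl (2E)-3-[(4R)-2,2-dimethyl-1,3-dioxolan-4-yl]prop-2-enoate, anti to the allylic C–O bond (1,2-induction), followed by Dieckmann closure on warming, should give methyl (3R)-7-(benzyloxy)-3-[(4R)-2,2-dimethyl-1,3-dioxolan-4-yl]-1-hydroxy-6-methoxy-3,4-dihydronaphthalene-2-carboxylate F3. H5IO6 in EtOAc cleaves the acetonide and the glycol to methyl (3R)-7-(benzyloxy)-3-formyl-1-hydroxy-6-methoxy-3,4-dihydronaphthalene-2-carboxylate F4. NaBH4 (MeOH, −40 °C) gives methyl (3R)-7-(benzyloxy)-1-hydroxy-3-(hydroxymethyl)-6-methoxy-3,4-dihydronaphthalene-2-carboxylate F5, and TBSCl/imidazole returns 11.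

Step 8. Saturation of the tetrasubstituted, doubly conjugated C1=C2 bond may be slow. During that time palladium may dehydrogenate ring B to the arylnaphthalene, or deliver hydrogen to the face that carries the C3 side chain (poor facial selectivity). The fallback replaces conformational shielding by ring-fusion control; it sets out from 15 and comes back at 18. Bu4NF in THF removes the silyl group, and the alkoxide lactonizes onto the C2 ester to give (3aR)-7-(benzyloxy)-9-[4-(benzyloxy)-3-methoxyphenyl]-6-methoxy-3a,4-dihydronaphtho[2,3-c]furan-1(3H)-one F6. Hydrogenation (H2, Pd/C, EtOAc) should then add to the convex face, that of the C3a hydrogen, because only this gives a cis-fused γ-lactone; with loss of the benzyl ethers it gives (3aR,9S,9aS)-7-hydroxy-9-(4-hydroxy-3-methoxyphenyl)-6-methoxy-3a,4,9,9a-tetrahydronaphtho[2,3-c]furan-1(3H)-one F7. LiAlH4 opens F7 to 18.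

Step 2. Acylation may occur ortho to the benzyloxy group instead of para to OMe (poor regioselectivity), and the acid catalyst may cleave the benzyl ether (loss of a protecting group). The fallback sets out from 3 and comes back at 5. N-bromosuccinimide in MeCN at 0 °C brominates para to OMe without a Lewis acid and should give 1-(benzyloxy)-5-bromo-2-methoxy-4-methylbenzene F8. Bromine–lithium exchange (n-BuLi, THF, −78 °C) and acylation with N-methoxy-N-methylacetamide then give 5.

**Further compounds**

F1 | step 5 | 5-(benzyloxy)-4-methoxy-2-methylbenzoic acid | Cc1cc(OC)c(OCc2ccccc2)cc1C(=O)O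
F2 | step 5 | methyl 5-(benzyloxy)-4-methoxy-2-methylbenzoate | COC(=O)c1cc(OCc2ccccc2)c(OC)cc1C
F3 | step 5 | methyl (3R)-7-(benzyloxy)-3-[(4R)-2,2-dimethyl-1,3-dioxolan-4-yl]-1-hydroxy-6-methoxy-3,4-dihydronaphthalene-2-carboxylate | COC(=O)C1=C(O)c2cc(OCc3ccccc3)c(OC)cc2C[C@H]1[C@@H]1COC(C)(C)O1
F4 | step 5 | methyl (3R)-7-(benzyloxy)-3-formyl-1-hydroxy-6-methoxy-3,4-dihydronaphthalene-2-carboxylate | COC(=O)C1=C(O)c2cc(OCc3ccccc3)c(OC)cc2C[C@H]1C=O
F5 | step 5 | methyl (3R)-7-(benzyloxy)-1-hydroxy-3-(hydroxymethyl)-6-methoxy-3,4-dihydronaphthalene-2-carboxylate | COC(=O)C1=C(O)c2cc(OCc3ccccc3)c(OC)cc2C[C@H]1CO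
F6 | step 8 | (3aR)-7-(benzyloxy)-9-[4-(benzyloxy)-3-methoxyphenyl]-6-methoxy-3a,4-dihydronaphtho[2,3-c]furan-1(3H)-one | O=C1OC[C@@H]2Cc3cc(OC)c(OCc4ccccc4)cc3C(c3ccc(OCc4ccccc4)c(OC)c3)=C12
F7 | step 8 | (3aR,9S,9aS)-7-hydroxy-9-(4-hydroxy-3-methoxyphenyl)-6-methoxy-3a,4,9,9a-tetrahydronaphtho[2,3-c]furan-1(3H)-one | O=C1OC[C@@H]2Cc3cc(OC)c(O)cc3[C@H](c3ccc(O)c(OC)c3)[C@H]12
F8 | step 2 | 1-(benzyloxy)-5-bromo-2-methoxy-4-methylbenzene | Cc1cc(OC)c(OCc2ccccc2)cc1Br
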